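The winter run differs from the noon flask you take over in its substrate, 0.120 M against 0.0300 M; partner and catalyst are charged alike.

| flask | substrate | partner | catalyst | time |
|---|---|---|---|---|
| winter | 0.120 M | 0.120 M | 2.40 × 10⁻⁴ M |  |
| midnight | 0.120 M | 0.180 M | 2.40 × 10⁻⁴ M |  |
| spring | 0.120 M | 0.120 M | 1.20 × 10⁻⁴ M |  |
| noon | 0.0300 M | 0.120 M | 2.40 × 10⁻⁴ M | 6.0 h |

| run | time / h | [target] / M |
|---|---|---|
| winter run | 0.22 | 0.0037 |
| winter run | 0.65 | 0.0066 |
| winter run | 1.2 | 0.0181 |
| winter run | 2.0 | 0.0364 |
| winter run | 2.8 | 0.0569 |
| winter run | 3.8 | 0.0741 |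
| winter run | 4.8 | 0.0905 |
| winter run | 6.0 | 0.0974 |
| midnight run | 0.22 | 0 |
| midnight run | 0.65 | 0.0076 |
| midnight run | 1.2 | 0.0215 |
| midnight run | 2.0 | 0.0486 |
| midnight run | 2.8 | 0.0725 |
| midnight run | 3.8 | 0.0931 |
| midnight run | 4.8 | 0.1060 |
| midnight run | 6.0 | 0.1133 |
| spring run | 0.22 | 0.0043 |
| spring run | 0.65 | 0.0030 |
| spring run | 1.2 | 0.0104 |
| spring run | 2.0 | 0.0247 |
| spring run | 2.8 | 0.0372 |
| spring run | 3.8 | 0.0608 |
| spring run | 4.8 | 0.0752 |
| spring run | 6.0 | 0.0858 |

(each reading ± 0.002 M)

- how the opening rate goes with [catalyst] round the charge of the winter run: the exponent of the rate at two percent of substrate gone to target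
- how the opening rate goes with [partner] round the charge of the winter run: the exponent of the rate at two percent of substrate gone to target
- target in the noon run at 6.0 h, as a share of the substrate charged

- Overall: substrate + partner -> target, with catalyst as catalyst.
- Constant volume, constant temperature.
- Bound and free are read together.
- An order is taken over about fifteen percent of the charge, up and down.

We divide the rate of making target by the substrate left and call this the pace, which is what a pseudo-first-order constant would be if it held still. Over the first 1.2 h of the winter run it reads 0.136 h⁻¹, the opening pace.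

| Run | Opening pace, to 1.2 h | Middle pace, 2.0 h to 3.8 h |
|---|---|---|
| winter | 0.136 h⁻¹ | 0.323 h⁻¹ |
| midnight | 0.164 h⁻¹ | 0.503 h⁻¹ |
| spring | 0.0755 h⁻¹ | 0.260 h⁻¹ |

The winter pace climbs as target gathers, so we read it as following the target made. Spring opens at 0.555 of the winter pace, which we read as an exponent of 0.849 in catalyst.

In the noon flask substrate is the limiting reagent, so target stays below the winter middle stretch's average. We therefore hold the noon flask at the winter opening pace. At 6.0 h we expect 55.8%: 0.0167 M target, 0.0133 M substrate and 0.103 M partner. Taken as a steady climb, that end value averages 0.00835 M target, against 0.00905 M over the winter opening.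

Leave the partner as charged: at 1.2 h the midnight run stood 0.00340 M above winter, with scatter 0.002 M, too near to read an exponent.

The forecast gives 0.5 for catalyst, 0.65 for partner and 93% for noon, reasoning: “With partner near 0.105 M, k is about 0.55 per hour.”

The flask gives 0.83, −0.22 and 60.6%.

    catalyst + substrate → catalyst-substrate complex (745.2 L mol⁻¹ h⁻¹)
    catalyst-substrate complex + partner → target + catalyst (16560 L mol⁻¹ h⁻¹)
    substrate + partner + target → 2 target (63.72 L² mol⁻² h⁻¹)
    catalyst + partner ⇌ idle catalyst-reagent complex, settled at all times (8.390 L mol⁻¹)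

That noon share means an average pace of 0.155 h⁻¹, against 0.136 h⁻¹ at the winter opening and 0.55 in the forecast. Target itself supplies part of it: with the step substrate + partner + target taken away, the noon run falls from 60.6% to 42.2%, an average pace of 0.0914 h⁻¹.

The earlier runs and the new flask come from a simulation for substances that don't exist; the scatter is artificial.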